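## Retrosynthetic overview

- U, M and L are the top, middle and bottom epicatechin units. The target comes from hydrogenolysis of the fully benzylated tri-gallate, which comes from threefold galloylation of the benzylated trimer triol.
- The strategy rests on ring C of M (O1–C2–C3–C4–C4a–C8a). Its C2–C3 bond is cut so that C2, carrying ring B, sits on O1 as an α-aryl vinyl ether, and C3 is a vinyl group on the diarylmethine C4, which is bonded to C4a of M and C8 of L.
- C2 and C3 of M come from the 2-aryl-4H-chromene by epoxidation anti to the C4 aryl and hydride opening at C2 with inversion. The chromene comes from ring-closing metathesis of the diene. This is the only ring made in the route; all other rings come from (−)-epicatechin and the aromatic building blocks.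
- The diene comes from Tebbe methylenation of the O1 aryl ester of a phenol. That phenol carries U at C8 (Friedel–Crafts reaction with C4-activated epicatechin) and the C4 methine (iridium-catalysed branched allylation of 3,5-bis(benzyloxy)phenol by the vinyl carbinol of L, which sets C4 of M).

Key step: step 12

Remark: 3,5-bis(benzyloxy)phenol and 3,4-bis(benzyloxy)benzoic acid are taken as purchasable benzyl-protected forms of phloroglucinol and protocatechuic acid. 3,4,5-Tris(benzyloxy)benzoic acid, the benzyl-protected form of gallic acid, is likewise bought and serves as the acylating reagent of step 16, where three molecules of it are taken up per molecule of triol 19.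

Remark: the (S)-ligand is assumed to give the (R)-methine in the allylation of step 6; if the sense of induction is the opposite, the (R)-ligand is used with no other change.

Abbreviations used in names:
- L-8-yl = (2R,3R)-5,7-bis(benzyloxy)-2-[3,4-bis(benzyloxy)phenyl]-3-(tert-butyldimethylsilyloxy)chroman-8-yl
- U-4-yl = the same protected chroman bonded through C4, with the C4 substituent trans to the 3-silyloxy group (4β)

## Route

Step 1
Reactants: 1 (−)-epicatechin
Product: 2 5,7,3′,4′-tetra-O-benzyl-(−)-epicatechin (2R,3R; 3-OH free)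
Conditions: BnBr, K2CO3, DMF, 0 °C → rt
Reagents that add atoms: benzyl bromide (BrCc1ccccc1)
Why: Williamson etherification of the four phenols with a carbonate base leaves the less acidic secondary 3-OH free and does not touch C2 or C3.

Step 2
Reactants: 2 5,7,3′,4′-tetra-O-benzyl-(−)-epicatechin
Product: 3 3-O-tert-butyldimethylsilyl-5,7,3′,4′-tetra-O-benzyl-(−)-epicatechin
Conditions: TBSCl, imidazole, DMF, rt
Reagents that add atoms: tert-butyldimethylsilyl chloride (CC(C)(C)[Si](C)(C)Cl)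
Why: Imidazole-promoted silylation of the only free hydroxyl gives an ether that should survive the organolithium, Lewis acid, Tebbe, metathesis and hydride steps.

Step 3
Reactants: 3 3-O-TBS-tetra-O-benzyl-epicatechin
Product: 4 8-bromo-3-O-TBS-5,7,3′,4′-tetra-O-benzyl-epicatechin
Conditions: NBS, CH2Cl2, −78 °C → rt
Reagents that add atoms: N-bromosuccinimide (BrN1C(=O)CCC1=O)
Why: Electrophilic aromatic bromination should go to C8, flanked by O1 and one benzyloxy group, since C6 lies between two benzyloxy groups.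

Step 4
Reactants: 4 8-bromo-3-O-TBS-tetra-O-benzyl-epicatechin
Product: 6 3-O-TBS-5,7,3′,4′-tetra-O-benzyl-epicatechin-8-carbaldehyde, via aryllithium 5 (not isolated)
Conditions: t-BuLi, THF, −78 °C; DMF; then H2O
Reagents that add atoms: N,N-dimethylformamide (CN(C)C=O)
Why: Bromine–lithium exchange at −78 °C is faster than benzylic deprotonation, and the aryllithium is formylated by DMF (Bouveault aldehyde synthesis).

Step 5
Reactants: 6 L-8-carbaldehyde
Product: 7 1-(L-8-yl)prop-2-en-1-ol (both carbinol epimers)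
Conditions: CH2=CHMgBr, THF, −78 → 0 °C; then H2O
Reagents that add atoms: vinylmagnesium bromide (C=C[Mg]Br)
Why: Grignard 1,2-addition to the aldehyde; the carbinol configuration does not matter because this carbon becomes a planar allyl terminus in step 6.

Step 6
Reactants: 7 1-(L-8-yl)prop-2-en-1-ol; 8 3,5-bis(benzyloxy)phenol
Product: 9 3,5-bis(benzyloxy)-2-[(1R)-1-(L-8-yl)prop-2-en-1-yl]phenol
Conditions: [Ir(cod)Cl]2 (cat.), (S)-N-(dinaphtho[2,1-d:1′,2′-f][1,3,2]dioxaphosphepin-4-yl)-5H-dibenzo[b,f]azepine (cat.), Zn(OTf)2 (cat.), 8 (3 equiv), ClCH2CH2Cl, rt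
Reagents that add atoms: none
Why: Proposed new method: acid-assisted ionisation of either epimer of 7 by the iridium–phosphoramidite-olefin complex should give one η3-allyl complex of trivalent iridium. Phenol 8 should attack it through an ortho carbon at the aryl-bearing terminus, anti to the metal (Friedel–Crafts allylic alkylation), so the ligand alone fixes the diarylmethine as (R). The phenol O–H next to the new bond stays free as the future O1. Any O-allyl ether should re-ionise under these conditions and end as the C-allyl product, and the carbon between the two benzyloxy groups is the more hindered site. The closest known reactions are the iridium-catalysed enantioselective C1-allylation of 2-naphthols with aryl vinyl carbinols and the arene-terminated iridium-catalysed polyene cyclisation.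

Step 7
Reactants: 3 3-O-TBS-tetra-O-benzyl-epicatechin
Product: 10 (2R,3R,4S)-4-(2-ethoxyethoxy)-3-O-TBS-5,7,3′,4′-tetra-O-benzyl-epicatechin (3,4-trans)
Conditions: DDQ, EtOCH2CH2OH, CH2Cl2, rt
Reagents that add atoms: 2-ethoxyethanol (CCOCCO)
Why: DDQ removes hydride from the benzylic C4–H activated by ring A, and the alcohol adds to the cation anti to the 3-silyloxy group (oxidative benzylic etherification), giving the 4β ether.

Step 8
Reactants: 9 ortho-(1-arylallyl)phenol; 10 4-(2-ethoxyethoxy) electrophile of U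
Product: 11 3,5-bis(benzyloxy)-2-[(1R)-1-(L-8-yl)prop-2-en-1-yl]-6-(U-4-yl)phenol (C4 of U 3,4-trans)
Conditions: TMSOTf (cat.), CH2Cl2, −78 → −40 °C; then aq. NaHCO3
Reagents that add atoms: none
Why: TMSOTf ionises the C4 ether to the ring-A-stabilised cation, which undergoes Friedel–Crafts attack by the phenol ring of 9 at its one open position ortho to OH (the other open carbon lies between two benzyloxy groups), from the face anti to the 3-OTBS group, so the 4β interflavan bond should form.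

Step 9
Reactants: 12 3,4-bis(benzyloxy)benzoic acid
Product: 13 3,4-bis(benzyloxy)benzoyl chloride
Conditions: (COCl)2, DMF (cat.), CH2Cl2, 0 °C → rt
Reagents that add atoms: oxalyl chloride (ClC(=O)C(Cl)=O)
Why: Acyl chloride formation through the Vilsmeier-type chloroiminium species.

Step 10
Reactants: 11 U–ring A–L phenol; 13 3,4-bis(benzyloxy)benzoyl chloride
Product: 14 3,4-bis(benzyloxy)benzoate of phenol 11 (ester on the future O1)
Conditions: Et3N, DMAP, CH2Cl2, rt → 40 °C
Reagents that add atoms: none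
Why: DMAP-catalysed O-acylation of the only free hydroxyl, the hindered O1 phenol.

Step 11
Reactants: 14 O1 aryl ester
Product: 15 diene: 1-[3,4-bis(benzyloxy)phenyl]vinyl ether of phenol 11, with the vinyl group on the C4 methine
Conditions: Cp2Ti(μ-Cl)(μ-CH2)AlMe2, THF–toluene, −40 °C → rt
Reagents that add atoms: Tebbe reagent (C[Al-]1(C)C[Ti]([Cl+]1)(C1C=CC=C1)C1C=CC=C1)
Why: Tebbe methylenation: the titanium methylidene adds to the ester C=O and the oxatitanacyclobutane collapses to the α-aryl vinyl ether, while the low temperature spares the terminal vinyl group.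

Step 12
Reactants: 15 diene
Product: 16 trimer in which M is a 2-[3,4-bis(benzyloxy)phenyl]-4H-chromene, with L on C4 and U on C8
Conditions: second-generation Grubbs catalyst (H2IMes)(PCy3)Cl2Ru=CHPh (10–20 mol%), 1,4-benzoquinone (cat.), toluene, 80 °C, argon sparge
Reagents that add atoms: none
Why: The ruthenium benzylidene should exchange onto the unhindered monosubstituted C4 vinyl group; the new alkylidene then adds intramolecularly to the 1,1-disubstituted α-aryl vinyl ether by [2+2] cycloaddition and cycloreverts, forming C2=C3 and releasing ethylene. The closest known reaction type is ring-closing metathesis of aryl vinyl ethers that carry an ortho allylic alkene, and of ester-derived enol ethers in general, to 4H-chromenes and other cyclic enol ethers. Ring C of M is closed as a six-membered ring from the 1,7-diene CH2=C2–O1–C8a–C4a–C4–C3H=CH2, in which the aromatic C8a–C4a bond holds the two alkenes cis and close. No stereocentre is formed, and C4 from step 6 keeps its configuration because no acid or base is present. The step needs initiation at the vinyl group and not at the enol ether, which the steric and electronic difference between the two alkenes should secure; it also needs the new double bond to stay at C2=C3 and not migrate through C4, which 1,4-benzoquinone (a scavenger of ruthenium hydrides) and removal of ethylene should secure. The neutral conditions also leave the acid-labile C4–C8 bond to U and the silyl and benzyl ethers untouched.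

Step 13
Reactants: 16 2-aryl-4H-chromene trimer
Product: 17 2,3-epoxide of 16, oxygen on the face anti to the C4 aryl (used crude)
Conditions: DMDO, acetone–CH2Cl2, −78 → −40 °C; volatiles removed cold
Reagents that add atoms: dimethyldioxirane (CC1(C)OO1)
Why: Neutral electrophilic epoxidation of the electron-rich enol ether; the pseudo-axial C4 aryl (unit L) shields one face of the nearly flat pyran ring, so oxygen should be delivered anti to it, which sets C3.

Step 14
Reactants: 17 2,3-epoxide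
Product: 18 benzylated trimer with free 3-OH on M (2,3-cis, 3,4-trans) and TBS on O3 of U and L
Conditions: LiBHEt3, THF, −78 → 0 °C; then H2O
Reagents that add atoms: none
Why: The non-Lewis-acidic borohydride should open the acetal-type epoxide at C2 in an SN2-like way, anti to the leaving oxygen, as in hydride opening of aryl glycal epoxides; C2 is inverted, so the aryl ends cis to the 3-OH while C3–O stays trans to the C4 aryl.

Step 15
Reactants: 18 bis-TBS trimer
Product: 19 dodeca-O-benzyl procyanidin C1 (3-OH free on U, M and L)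
Conditions: TBAF, THF, rt → 40 °C
Reagents that add atoms: none
Why: Fluoride-driven cleavage of the two secondary silyl ethers; benzyl ethers and stereocentres are untouched.

Step 16
Reactants: 19 dodeca-O-benzyl procyanidin C1 (trimer triol)
Product: 20 henicosa-O-benzyl procyanidin C1 3,3,3-tri-O-gallate
Conditions: 3,4,5-(BnO)3C6H2CO2H (6 equiv), DCC (6 equiv), DMAP (1.5 equiv), CH2Cl2, rt → 40 °C
Reagents that add atoms: 3,4,5-tris(benzyloxy)benzoic acid (OC(=O)c1cc(OCc2ccccc2)c(OCc2ccccc2)c(OCc2ccccc2)c1)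
Why: Steglich esterification: DCC activates the acid as the O-acylisourea and DMAP passes the acyl group on as the N-acylpyridinium ion to each of the three axial secondary 3-hydroxyls, so three molecules of the acid are taken up and C3 keeps its configuration because no C–O bond at C3 is broken.

Step 17
Reactants: 20 fully benzylated tri-gallate
Product: 21 procyanidin C1 3,3,3-tri-O-gallate
Conditions: H2 (1 atm), Pd(OH)2 on carbon, THF–MeOH–H2O, rt
Reagents that add atoms: none
Why: Hydrogenolysis of all 21 benzyl ethers under neutral conditions should leave the gallate esters, the interflavan bonds and all nine stereocentres intact.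

## Compound list

1 | (−)-epicatechin | O[C@@H]1Cc2c(O)cc(O)cc2O[C@@H]1c1ccc(O)c(O)c1 | starting material
2 | 5,7,3′,4′-tetra-O-benzyl-(−)-epicatechin | O[C@@H]1Cc2c(OCc3ccccc3)cc(OCc3ccccc3)cc2O[C@@H]1c1ccc(OCc2ccccc2)c(OCc2ccccc2)c1 | intermediate
3 | 3-O-TBS-5,7,3′,4′-tetra-O-benzyl-(−)-epicatechin | CC(C)(C)[Si](C)(C)O[C@@H]1Cc2c(OCc3ccccc3)cc(OCc3ccccc3)cc2O[C@@H]1c1ccc(OCc2ccccc2)c(OCc2ccccc2)c1 | intermediate
4 | 8-bromo-3-O-TBS-5,7,3′,4′-tetra-O-benzyl-epicatechin | CC(C)(C)[Si](C)(C)O[C@@H]1Cc2c(OCc3ccccc3)cc(OCc3ccccc3)c(Br)c2O[C@@H]1c1ccc(OCc2ccccc2)c(OCc2ccccc2)c1 | intermediate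
5 | 8-lithio-3-O-TBS-5,7,3′,4′-tetra-O-benzyl-epicatechin | CC(C)(C)[Si](C)(C)O[C@@H]1Cc2c(OCc3ccccc3)cc(OCc3ccccc3)c([Li])c2O[C@@H]1c1ccc(OCc2ccccc2)c(OCc2ccccc2)c1 | intermediate (not isolated)
6 | 3-O-TBS-5,7,3′,4′-tetra-O-benzyl-epicatechin-8-carbaldehyde | CC(C)(C)[Si](C)(C)O[C@@H]1Cc2c(OCc3ccccc3)cc(OCc3ccccc3)c(C=O)c2O[C@@H]1c1ccc(OCc2ccccc2)c(OCc2ccccc2)c1 | intermediate
7 | 1-(L-8-yl)prop-2-en-1-ol, both carbinol epimers | CC(C)(C)[Si](C)(C)O[C@@H]1Cc2c(OCc3ccccc3)cc(OCc3ccccc3)c(C(O)C=C)c2O[C@@H]1c1ccc(OCc2ccccc2)c(OCc2ccccc2)c1 | intermediate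
8 | 3,5-bis(benzyloxy)phenol | Oc1cc(OCc2ccccc2)cc(OCc2ccccc2)c1 | starting material
9 | 3,5-bis(benzyloxy)-2-[(1R)-1-(L-8-yl)prop-2-en-1-yl]phenol | Oc1cc(OCc2ccccc2)cc(OCc2ccccc2)c1[C@H](c1c(OCc2ccccc2)cc(OCc2ccccc2)c2c1O[C@H](c1ccc(OCc3ccccc3)c(OCc3ccccc3)c1)[C@H](O[Si](C)(C)C(C)(C)C)C2)C=C | intermediate
10 | (2R,3R,4S)-4-(2-ethoxyethoxy)-3-O-TBS-5,7,3′,4′-tetra-O-benzyl-epicatechin | CCOCCO[C@H]1c2c(OCc3ccccc3)cc(OCc3ccccc3)cc2O[C@H](c2ccc(OCc3ccccc3)c(OCc3ccccc3)c2)[C@@H]1O[Si](C)(C)C(C)(C)C | intermediate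
11 | 3,5-bis(benzyloxy)-2-[(1R)-1-(L-8-yl)prop-2-en-1-yl]-6-(U-4-yl)phenol | Oc1c([C@H]2c3c(OCc4ccccc4)cc(OCc4ccccc4)cc3O[C@H](c3ccc(OCc4ccccc4)c(OCc4ccccc4)c3)[C@@H]2O[Si](C)(C)C(C)(C)C)c(OCc2ccccc2)cc(OCc2ccccc2)c1[C@H](c1c(OCc2ccccc2)cc(OCc2ccccc2)c2c1O[C@H](c1ccc(OCc3ccccc3)c(OCc3ccccc3)c1)[C@H](O[Si](C)(C)C(C)(C)C)C2)C=C | intermediate
12 | 3,4-bis(benzyloxy)benzoic acid | OC(=O)c1ccc(OCc2ccccc2)c(OCc2ccccc2)c1 | starting material
13 | 3,4-bis(benzyloxy)benzoyl chloride | ClC(=O)c1ccc(OCc2ccccc2)c(OCc2ccccc2)c1 | intermediate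
14 | 3,4-bis(benzyloxy)benzoate of phenol 11 | O=C(c1ccc(OCc2ccccc2)c(OCc2ccccc2)c1)Oc1c([C@H]2c3c(OCc4ccccc4)cc(OCc4ccccc4)cc3O[C@H](c3ccc(OCc4ccccc4)c(OCc4ccccc4)c3)[C@@H]2O[Si](C)(C)C(C)(C)C)c(OCc2ccccc2)cc(OCc2ccccc2)c1[C@H](c1c(OCc2ccccc2)cc(OCc2ccccc2)c2c1O[C@H](c1ccc(OCc3ccccc3)c(OCc3ccccc3)c1)[C@H](O[Si](C)(C)C(C)(C)C)C2)C=C | intermediate
15 | diene: 1-[3,4-bis(benzyloxy)phenyl]vinyl ether of phenol 11 | C=C(c1ccc(OCc2ccccc2)c(OCc2ccccc2)c1)Oc1c([C@H]2c3c(OCc4ccccc4)cc(OCc4ccccc4)cc3O[C@H](c3ccc(OCc4ccccc4)c(OCc4ccccc4)c3)[C@@H]2O[Si](C)(C)C(C)(C)C)c(OCc2ccccc2)cc(OCc2ccccc2)c1[C@H](c1c(OCc2ccccc2)cc(OCc2ccccc2)c2c1O[C@H](c1ccc(OCc3ccccc3)c(OCc3ccccc3)c1)[C@H](O[Si](C)(C)C(C)(C)C)C2)C=C | intermediate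
16 | 2-aryl-4H-chromene trimer (M ring C closed, C2=C3; L on C4, U on C8) | C1(c2ccc(OCc3ccccc3)c(OCc3ccccc3)c2)=C[C@@H](c2c(OCc3ccccc3)cc(OCc3ccccc3)c3c2O[C@H](c2ccc(OCc4ccccc4)c(OCc4ccccc4)c2)[C@H](O[Si](C)(C)C(C)(C)C)C3)c2c(OCc3ccccc3)cc(OCc3ccccc3)c([C@H]3c4c(OCc5ccccc5)cc(OCc5ccccc5)cc4O[C@H](c4ccc(OCc5ccccc5)c(OCc5ccccc5)c4)[C@@H]3O[Si](C)(C)C(C)(C)C)c2O1 | intermediate
17 | 2,3-epoxide of 16, oxygen anti to the C4 aryl | O1[C@@H]2[C@@H](c3c(OCc4ccccc4)cc(OCc4ccccc4)c4c3O[C@H](c3ccc(OCc5ccccc5)c(OCc5ccccc5)c3)[C@H](O[Si](C)(C)C(C)(C)C)C4)c3c(OCc4ccccc4)cc(OCc4ccccc4)c([C@H]4c5c(OCc6ccccc6)cc(OCc6ccccc6)cc5O[C@H](c5ccc(OCc6ccccc6)c(OCc6ccccc6)c5)[C@@H]4O[Si](C)(C)C(C)(C)C)c3O[C@]12c1ccc(OCc2ccccc2)c(OCc2ccccc2)c1 | intermediate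
18 | dodeca-O-benzyl procyanidin C1 with TBS on O3 of U and L and free 3-OH on M | O[C@@H]1[C@@H](c2c(OCc3ccccc3)cc(OCc3ccccc3)c3c2O[C@H](c2ccc(OCc4ccccc4)c(OCc4ccccc4)c2)[C@H](O[Si](C)(C)C(C)(C)C)C3)c2c(OCc3ccccc3)cc(OCc3ccccc3)c([C@H]3c4c(OCc5ccccc5)cc(OCc5ccccc5)cc4O[C@H](c4ccc(OCc5ccccc5)c(OCc5ccccc5)c4)[C@@H]3O[Si](C)(C)C(C)(C)C)c2O[C@@H]1c1ccc(OCc2ccccc2)c(OCc2ccccc2)c1 | intermediate
19 | dodeca-O-benzyl procyanidin C1 (three free 3-OH) | O[C@@H]1[C@@H](c2c(OCc3ccccc3)cc(OCc3ccccc3)c3c2O[C@H](c2ccc(OCc4ccccc4)c(OCc4ccccc4)c2)[C@H](O)C3)c2c(OCc3ccccc3)cc(OCc3ccccc3)c([C@H]3c4c(OCc5ccccc5)cc(OCc5ccccc5)cc4O[C@H](c4ccc(OCc5ccccc5)c(OCc5ccccc5)c4)[C@@H]3O)c2O[C@@H]1c1ccc(OCc2ccccc2)c(OCc2ccccc2)c1 | intermediate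
20 | henicosa-O-benzyl procyanidin C1 3,3,3-tri-O-gallate | O=C(O[C@@H]1[C@@H](c2c(OCc3ccccc3)cc(OCc3ccccc3)c3c2O[C@H](c2ccc(OCc4ccccc4)c(OCc4ccccc4)c2)[C@H](OC(=O)c2cc(OCc4ccccc4)c(OCc4ccccc4)c(OCc4ccccc4)c2)C3)c2c(OCc3ccccc3)cc(OCc3ccccc3)c([C@H]3c4c(OCc5ccccc5)cc(OCc5ccccc5)cc4O[C@H](c4ccc(OCc5ccccc5)c(OCc5ccccc5)c4)[C@@H]3OC(=O)c3cc(OCc4ccccc4)c(OCc4ccccc4)c(OCc4ccccc4)c3)c2O[C@@H]1c1ccc(OCc2ccccc2)c(OCc2ccccc2)c1)c1cc(OCc2ccccc2)c(OCc2ccccc2)c(OCc2ccccc2)c1 | intermediate
21 | procyanidin C1 3,3,3-tri-O-gallate | O=C(O[C@@H]1[C@@H](c2c(O)cc(O)c3c2O[C@H](c2ccc(O)c(O)c2)[C@H](OC(=O)c2cc(O)c(O)c(O)c2)C3)c2c(O)cc(O)c([C@H]3c4c(O)cc(O)cc4O[C@H](c4ccc(O)c(O)c4)[C@@H]3OC(=O)c3cc(O)c(O)c(O)c3)c2O[C@@H]1c1ccc(O)c(O)c1)c1cc(O)c(O)c(O)c1 | target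

## Step count and risks

Total step count: 17. Longest linear sequence: 15 steps (steps 1–6, 8, 10–17).

Steps most likely to fail:

1. Step 6 (Proposed new method). What may go wrong is O-allylation, or uncatalysed ionisation of 7, either of which would lose branched regiochemistry and facial control; turnover may also stop at the allyl terminus flanked by two ortho oxygens. The fallback uses known chemistry and sets out from aldehyde 6. Horner–Wadsworth–Emmons olefination (triethyl phosphonoacetate, NaH, THF) should give ethyl (E)-3-(L-8-yl)acrylate F1. Reduction with i-Bu2AlH gives (E)-3-(L-8-yl)prop-2-en-1-ol F2. Mitsunobu etherification with phenol 8 (PPh3, DIAD) gives 3,5-bis(benzyloxy)phenyl (E)-3-(L-8-yl)allyl ether F3. Thermal aromatic Claisen rearrangement (N,N-diethylaniline, 160 °C) moves the allyl unit to the ortho carbon with allylic transposition and gives 9 together with its methine epimer F4. These are diastereomers because L is enantiopure, so they are separated by chromatography, and the route is rejoined at 9. This fallback gives up catalyst control of C4 and relies on separation.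

2. Step 12 (key step). What may go wrong is failure of the ring-closing metallacycle to form at the hindered 1,1-disubstituted enol ether, or ruthenium-hydride-induced migration of the double bond through C4. The fallback sets out from ester 14 and skips 15. A reduced titanium ethylidene reagent (TiCl4, Zn, PbCl2 (cat.), TMEDA, CH3CHBr2, THF–CH2Cl2; Takai–Utimoto type) exchanges onto the C4 vinyl group, and the titanium alkylidene then adds to the ester carbonyl (olefinic ester cyclisation, a carbonyl–olefin metathesis). This forms the same C2=C3 bond and comes back at chromene 16. No compound outside the list is made (F0).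

3. Step 14 (with step 13). What may go wrong is ionisation of the epoxide to the 2-aryl oxocarbenium ion before hydride transfer, which would lose the inversion at C2 or lead to a 1,2-hydride shift to the flavan-3-one.

Further compounds
F1 | step 6 | ethyl (E)-3-(L-8-yl)acrylate | CCOC(=O)/C=C/c1c(OCc2ccccc2)cc(OCc2ccccc2)c2c1O[C@H](c1ccc(OCc3ccccc3)c(OCc3ccccc3)c1)[C@H](O[Si](C)(C)C(C)(C)C)C2
F2 | step 6 | (E)-3-(L-8-yl)prop-2-en-1-ol | OC/C=C/c1c(OCc2ccccc2)cc(OCc2ccccc2)c2c1O[C@H](c1ccc(OCc3ccccc3)c(OCc3ccccc3)c1)[C@H](O[Si](C)(C)C(C)(C)C)C2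
F3 | step 6 | 3,5-bis(benzyloxy)phenyl (E)-3-(L-8-yl)allyl ether | c1c(OCc2ccccc2)cc(OCc2ccccc2)cc1OC/C=C/c1c(OCc2ccccc2)cc(OCc2ccccc2)c2c1O[C@H](c1ccc(OCc3ccccc3)c(OCc3ccccc3)c1)[C@H](O[Si](C)(C)C(C)(C)C)C2
F4 | step 6 | 3,5-bis(benzyloxy)-2-[(1S)-1-(L-8-yl)prop-2-en-1-yl]phenol (methine epimer of 9) | Oc1cc(OCc2ccccc2)cc(OCc2ccccc2)c1[C@@H](c1c(OCc2ccccc2)cc(OCc2ccccc2)c2c1O[C@H](c1ccc(OCc3ccccc3)c(OCc3ccccc3)c1)[C@H](O[Si](C)(C)C(C)(C)C)C2)C=C
F0 | step 12 | none | none
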